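**Strategy.** Ring A is grown, not substituted. In flavan numbering, the phloroglucinol ring A carries oxygen on C5, C7 and C8a (O1) and the prenyl group on C8, between O7 and O1. This 1,3,5-pattern is disconnected to a vinylketene (from a 3-silyloxycyclobutenone) and a prenyl ynol ether joined through C2–C3–C4. One photochemical operation forms C4a–C8a, C7–C8 and C6–C7 and closes rings C and A, so C8 versus C6 never arises. The precursor 21 is the (S)-benzylic 5-methylhex-4-en-1-ynyl ether whose propyl chain ends in C2 of a 3-(triisopropylsilyloxy)cyclobutenone. C2 of the flavan comes from an asymmetric allylboration; the cyclobutenone is attached by Negishi coupling.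

Key step: step 10

Remark: flavan numbering (O1, C2, C3, C4, C4a, C5–C8, C8a) is used for all compounds; the benzylic ynol ether is assumed to be labile to heat and acid (retro-ene and [3,3] pathways), so from step 6 until it is consumed in step 10 every operation is kept at or below room temperature and free of acid.

Step 1
Reactants: 1 3-hydroxy-5-methoxybenzaldehyde
Product: 2 3-methoxy-5-(triisopropylsilyloxy)benzaldehyde
Conditions: TIPSCl, imidazole, DMF, 0 °C to rt
Reagents that add atoms: triisopropylsilyl chloride, CC(C)[Si](Cl)(C(C)C)C(C)C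
Why: Imidazole-promoted O-silylation of the phenol; the aryl TIPS ether should tolerate KH, n-BuLi at −78 °C and organozinc chemistry and falls to fluoride in the last step.

Step 2
Reactants: 2 3-methoxy-5-(triisopropylsilyloxy)benzaldehyde; 3 (−)-B-allyldiisopinocampheylborane
Product: 5 (S)-1-[3-methoxy-5-(triisopropylsilyloxy)phenyl]but-3-en-1-ol, via borinate ester 4 (not isolated)
Conditions: (−)-Ipc2B(allyl), Et2O, −78 °C; then NaBO3·4H2O, THF/H2O, rt
Reagents that add atoms: (−)-B-allyldiisopinocampheylborane, C=CCB([C@@H]1C[C@@H]2C[C@H]([C@H]1C)C2(C)C)[C@@H]1C[C@@H]2C[C@H]([C@H]1C)C2(C)C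
Why: Brown allylboration through a chair Zimmerman–Traxler transition state, in which the reagent derived from (+)-α-pinene delivers allyl to the Si face of an aryl aldehyde and so sets the carbinol carbon (later C2) as S.

Step 3
Reactants: 5 (S)-1-[3-methoxy-5-(triisopropylsilyloxy)phenyl]but-3-en-1-ol; 6 trichloroethylene
Product: 8 (S,E)-{3-[1-(1,2-dichlorovinyloxy)but-3-enyl]-5-methoxyphenoxy}triisopropylsilane, via potassium alkoxide 7 (not isolated)
Conditions: KH, THF, 0 °C; then trichloroethylene, −50 °C to rt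
Reagents that add atoms: trichloroethylene, ClC=C(Cl)Cl
Why: Dichlorovinyl ether synthesis in which base dehydrochlorinates trichloroethylene to dichloroacetylene and the alkoxide adds to it in anti fashion to give the E ether, the C–O bond at the stereocentre staying intact.

Step 4
Reactants: 8 (S,E)-{3-[1-(1,2-dichlorovinyloxy)but-3-enyl]-5-methoxyphenoxy}triisopropylsilane
Product: 10 (S,E)-3-(1,2-dichlorovinyloxy)-3-[3-methoxy-5-(triisopropylsilyloxy)phenyl]propan-1-ol, via aldehyde 9 (not isolated)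
Conditions: OsO4 (2 mol%), NaIO4, 2,6-lutidine, dioxane/H2O, rt; extractive work-up; then NaBH4, MeOH, 0 °C
Reagents that add atoms: osmium tetroxide (catalytic oxygen carrier), O=[Os](=O)(=O)=O; sodium periodate (terminal oxidant), [Na+].[O-]I(=O)(=O)=O
Why: Lemieux–Johnson cleavage followed by borohydride reduction, in which electrophilic OsO4 should select the monosubstituted alkene over the chlorine-deactivated enol ether and prompt reduction of β-oxy aldehyde 9 forestalls β-elimination.

Step 5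
Reactants: 10 (S,E)-3-(1,2-dichlorovinyloxy)-3-[3-methoxy-5-(triisopropylsilyloxy)phenyl]propan-1-ol
Product: 11 (S,E)-{3-[3-bromo-1-(1,2-dichlorovinyloxy)propyl]-5-methoxyphenoxy}triisopropylsilane
Conditions: CBr4, PPh3, CH2Cl2, 0 °C
Reagents that add atoms: carbon tetrabromide, BrC(Br)(Br)Br
Why: Appel bromination of the primary alcohol under neutral conditions; the bromide is introduced only after the alkoxide step (a γ-bromo alkoxide would close to an oxetane) and is the handle for zinc insertion.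

Step 6
Reactants: 11 (S,E)-{3-[3-bromo-1-(1,2-dichlorovinyloxy)propyl]-5-methoxyphenoxy}triisopropylsilane; 12 prenyl bromide
Product: 15 (S)-{3-[3-bromo-1-(5-methylhex-4-en-1-ynyloxy)propyl]-5-methoxyphenoxy}triisopropylsilane, via chloroalkynyl ether 13 (not isolated), via lithium acetylide 14 (not isolated)
Conditions: n-BuLi (2.1 equiv), THF, −78 °C; then CuI (10 mol%), prenyl bromide, −78 to 0 °C; Et3N-deactivated silica, below rt
Reagents that add atoms: prenyl bromide, CC(C)=CCBr
Why: Ynol ether synthesis by elimination and chlorine–lithium exchange (n-BuLi removes the vinyl proton and expels LiCl to give 13, a second equivalent gives acetylide 14), followed by CuI-catalysed SN2 allylation with prenyl bromide, which should outpace any reaction at the primary alkyl bromide at low temperature.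

Step 7
Reactants: 16 3-ethoxycyclobut-2-en-1-one
Product: 18 2-bromo-3-hydroxycyclobut-2-en-1-one, via bromo enol ether 17 (not isolated)
Conditions: NBS, MeCN/H2O, 0 °C; then 2 M HCl, rt
Reagents that add atoms: N-bromosuccinimide, O=C1CCC(=O)N1Br; water, O
Why: Electrophilic α-bromination of the vinylogous ester at C2 followed by acid hydrolysis of the enol ether should give the enol of 2-bromocyclobutane-1,3-dione, a vinylogous acid.

Step 8
Reactants: 18 2-bromo-3-hydroxycyclobut-2-en-1-one
Product: 19 2-bromo-3-(triisopropylsilyloxy)cyclobut-2-en-1-one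
Conditions: TIPSCl, Et3N, CH2Cl2, 0 °C; non-aqueous work-up, used without chromatography
Reagents that add atoms: triisopropylsilyl chloride, CC(C)[Si](Cl)(C(C)C)C(C)C
Why: O-Silylation of the vinylogous acid; the 1,3-dione is symmetrical, so only one silyl enol ether can form, and the bulky TIPS group slows hydrolysis of this vinylogous silyl ester.

Step 9
Reactants: 15 (S)-{3-[3-bromo-1-(5-methylhex-4-en-1-ynyloxy)propyl]-5-methoxyphenoxy}triisopropylsilane; 19 2-bromo-3-(triisopropylsilyloxy)cyclobut-2-en-1-one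
Product: 21 (S)-2-{3-[3-methoxy-5-(triisopropylsilyloxy)phenyl]-3-(5-methylhex-4-en-1-ynyloxy)propyl}-3-(triisopropylsilyloxy)cyclobut-2-en-1-one, via alkylzinc bromide 20 (not isolated)
Conditions: Zn* (activated zinc from ZnCl2 and lithium naphthalenide), THF, rt; then 19, Pd(OAc)2 (5 mol%), SPhos (10 mol%), THF, rt
Reagents that add atoms: none
Why: Negishi coupling in which activated zinc inserts into the primary bromide at room temperature, zerovalent palladium formed from Pd(OAc)2 adds oxidatively to the electron-poor vinyl bromide of 19, and SPhos favours reductive elimination over β-hydride elimination, all under neutral conditions that spare the ynol ether.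

Step 10
Reactants: 21 (S)-2-{3-[3-methoxy-5-(triisopropylsilyloxy)phenyl]-3-(5-methylhex-4-en-1-ynyloxy)propyl}-3-(triisopropylsilyloxy)cyclobut-2-en-1-one
Product: 26 (S)-2-[3-methoxy-5-(triisopropylsilyloxy)phenyl]-8-(3-methylbut-2-enyl)-5-(triisopropylsilyloxy)chroman-7-ol, via vinylketene 22 (not isolated), via fused cyclobutenone 23 (not isolated), via dienylketene 24 (not isolated), via cyclohexadienone 25 (not isolated)
Conditions: hν (350 nm, Pyrex), degassed toluene (0.005 M), 0 °C; then 60 °C in the dark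
Reagents that add atoms: none
Why: Proposed new method: photochemical 4π ring opening of 21 should give silyloxy vinylketene 22, whose ketene C=C adds [2+2] across the tethered ynol ether (carbonyl carbon C7 to the nucleophilic alkyne carbon C8, α-carbon C4a to the oxygen-bearing C8a) to give fused cyclobutenone 23, and thermal 4π opening to dienylketene 24, 6π electrocyclisation (C6–C7) and enolisation of dienone 25 then deliver phenol 26. The closest known reaction types are the intermolecular Danheiser benzannulation of cyclobutenones with alkoxy- and siloxyalkynes and intramolecular ketene–alkyne [2+2] cycloadditions; their tethered combination is untested. Ring C closes in the [2+2] event as a six-membered ring through the four-atom O1–C2–C3–C4 tether, and ring A closes by 6π electrocyclisation of a dienylketene whose central C4a=C8a double bond is held cis by ring C. No stereocentre is created in 26 (C4a of 23 is transient and both epimers converge), and C2 is a spectator whose C–O bond is never broken. The step needs regioselective cycloaddition and survival of the ynol ether: ynol ether polarity and tether length both demand the C7–C8/C4a–C8a pairing, so the C8 prenyl group, O5 and O7 follow from connectivity, while irradiation at 0 °C at high dilution keeps the benzylic ynol ether away from retro-ene and [3,3] pathways and suppresses ketene dimerisation, heat being applied only once the ynol ether is consumed.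

Step 11
Reactants: 26 (S)-2-[3-methoxy-5-(triisopropylsilyloxy)phenyl]-8-(3-methylbut-2-enyl)-5-(triisopropylsilyloxy)chroman-7-ol
Product: 27 (S)-2-(3-hydroxy-5-methoxyphenyl)-8-(3-methylbut-2-enyl)chroman-5,7-diol (CNP0173255.1)
Conditions: Bu4NF, AcOH, THF, 0 °C, argon
Reagents that add atoms: none
Why: Fluoride desilylation of both aryl TIPS ethers under buffered, oxygen-free conditions that protect the electron-rich prenylphloroglucinol; no bond to C2 is touched.

**Compound list**

1 | 3-hydroxy-5-methoxybenzaldehyde | COc1cc(O)cc(C=O)c1 | starting material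
2 | 3-methoxy-5-(triisopropylsilyloxy)benzaldehyde | COc1cc(O[Si](C(C)C)(C(C)C)C(C)C)cc(C=O)c1 | intermediate
3 | (−)-B-allyldiisopinocampheylborane (from (+)-α-pinene) | C=CCB([C@@H]1C[C@@H]2C[C@H]([C@H]1C)C2(C)C)[C@@H]1C[C@@H]2C[C@H]([C@H]1C)C2(C)C | starting material
4 | (S)-1-[3-methoxy-5-(triisopropylsilyloxy)phenyl]but-3-enyl diisopinocampheylborinate | B(O[C@@H](CC=C)c1cc(OC)cc(O[Si](C(C)C)(C(C)C)C(C)C)c1)([C@@H]1C[C@@H]2C[C@H]([C@H]1C)C2(C)C)[C@@H]1C[C@@H]2C[C@H]([C@H]1C)C2(C)C | intermediate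
5 | (S)-1-[3-methoxy-5-(triisopropylsilyloxy)phenyl]but-3-en-1-ol | O[C@@H](CC=C)c1cc(OC)cc(O[Si](C(C)C)(C(C)C)C(C)C)c1 | intermediate
6 | trichloroethylene | ClC=C(Cl)Cl | starting material
7 | potassium (S)-1-[3-methoxy-5-(triisopropylsilyloxy)phenyl]but-3-en-1-olate | [K+].[O-][C@@H](CC=C)c1cc(OC)cc(O[Si](C(C)C)(C(C)C)C(C)C)c1 | intermediate
8 | (S,E)-{3-[1-(1,2-dichlorovinyloxy)but-3-enyl]-5-methoxyphenoxy}triisopropylsilane | Cl/C=C(/Cl)O[C@@H](CC=C)c1cc(OC)cc(O[Si](C(C)C)(C(C)C)C(C)C)c1 | intermediate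
9 | (S,E)-3-(1,2-dichlorovinyloxy)-3-[3-methoxy-5-(triisopropylsilyloxy)phenyl]propanal | Cl/C=C(/Cl)O[C@@H](CC=O)c1cc(OC)cc(O[Si](C(C)C)(C(C)C)C(C)C)c1 | intermediate
10 | (S,E)-3-(1,2-dichlorovinyloxy)-3-[3-methoxy-5-(triisopropylsilyloxy)phenyl]propan-1-ol | Cl/C=C(/Cl)O[C@@H](CCO)c1cc(OC)cc(O[Si](C(C)C)(C(C)C)C(C)C)c1 | intermediate
11 | (S,E)-{3-[3-bromo-1-(1,2-dichlorovinyloxy)propyl]-5-methoxyphenoxy}triisopropylsilane | Cl/C=C(/Cl)O[C@@H](CCBr)c1cc(OC)cc(O[Si](C(C)C)(C(C)C)C(C)C)c1 | intermediate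
12 | prenyl bromide (1-bromo-3-methylbut-2-ene) | CC(C)=CCBr | starting material
13 | (S)-{3-[3-bromo-1-(chloroethynyloxy)propyl]-5-methoxyphenoxy}triisopropylsilane | ClC#CO[C@@H](CCBr)c1cc(OC)cc(O[Si](C(C)C)(C(C)C)C(C)C)c1 | intermediate
14 | (S)-({3-bromo-1-[3-methoxy-5-(triisopropylsilyloxy)phenyl]propoxy}ethynyl)lithium | [Li]C#CO[C@@H](CCBr)c1cc(OC)cc(O[Si](C(C)C)(C(C)C)C(C)C)c1 | intermediate
15 | (S)-{3-[3-bromo-1-(5-methylhex-4-en-1-ynyloxy)propyl]-5-methoxyphenoxy}triisopropylsilane | CC(C)=CCC#CO[C@@H](CCBr)c1cc(OC)cc(O[Si](C(C)C)(C(C)C)C(C)C)c1 | intermediate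
16 | 3-ethoxycyclobut-2-en-1-one | CCOC1=CC(=O)C1 | starting material
17 | 2-bromo-3-ethoxycyclobut-2-en-1-one | CCOC1=C(Br)C(=O)C1 | intermediate
18 | 2-bromo-3-hydroxycyclobut-2-en-1-one | OC1=C(Br)C(=O)C1 | intermediate
19 | 2-bromo-3-(triisopropylsilyloxy)cyclobut-2-en-1-one | CC(C)[Si](OC1=C(Br)C(=O)C1)(C(C)C)C(C)C | intermediate
20 | (S)-{3-[3-methoxy-5-(triisopropylsilyloxy)phenyl]-3-(5-methylhex-4-en-1-ynyloxy)propyl}zinc bromide | CC(C)=CCC#CO[C@@H](CC[Zn]Br)c1cc(OC)cc(O[Si](C(C)C)(C(C)C)C(C)C)c1 | intermediate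
21 | (S)-2-{3-[3-methoxy-5-(triisopropylsilyloxy)phenyl]-3-(5-methylhex-4-en-1-ynyloxy)propyl}-3-(triisopropylsilyloxy)cyclobut-2-en-1-one | CC(C)=CCC#CO[C@@H](CCC1=C(O[Si](C(C)C)(C(C)C)C(C)C)CC1=O)c1cc(OC)cc(O[Si](C(C)C)(C(C)C)C(C)C)c1 | intermediate
22 | (S)-2-{3-[3-methoxy-5-(triisopropylsilyloxy)phenyl]-3-(5-methylhex-4-en-1-ynyloxy)propyl}-3-(triisopropylsilyloxy)buta-1,3-dien-1-one | CC(C)=CCC#CO[C@@H](CCC(=C=O)C(=C)O[Si](C(C)C)(C(C)C)C(C)C)c1cc(OC)cc(O[Si](C(C)C)(C(C)C)C(C)C)c1 | intermediate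
23 | (3S)-3-[3-methoxy-5-(triisopropylsilyloxy)phenyl]-8-(3-methylbut-2-enyl)-6-[1-(triisopropylsilyloxy)vinyl]-2-oxabicyclo[4.2.0]oct-1(8)-en-7-one (either configuration at C6, the later C4a) | CC(C)=CCC1=C2O[C@H](c3cc(OC)cc(O[Si](C(C)C)(C(C)C)C(C)C)c3)CCC2(C(=C)O[Si](C(C)C)(C(C)C)C(C)C)C1=O | intermediate
24 | 2-{(2S)-2-[3-methoxy-5-(triisopropylsilyloxy)phenyl]-5-[1-(triisopropylsilyloxy)vinyl]-3,4-dihydro-2H-pyran-6-yl}-5-methylhexa-1,4-dien-1-one | CC(C)=CCC(=C=O)C1=C(C(=C)O[Si](C(C)C)(C(C)C)C(C)C)CC[C@@H](c2cc(OC)cc(O[Si](C(C)C)(C(C)C)C(C)C)c2)O1 | intermediate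
25 | (S)-2-[3-methoxy-5-(triisopropylsilyloxy)phenyl]-8-(3-methylbut-2-enyl)-5-(triisopropylsilyloxy)-2,3,4,6-tetrahydro-7H-chromen-7-one | CC(C)=CCC1=C2O[C@H](c3cc(OC)cc(O[Si](C(C)C)(C(C)C)C(C)C)c3)CCC2=C(O[Si](C(C)C)(C(C)C)C(C)C)CC1=O | intermediate
26 | (S)-2-[3-methoxy-5-(triisopropylsilyloxy)phenyl]-8-(3-methylbut-2-enyl)-5-(triisopropylsilyloxy)chroman-7-ol | COc1cc(O[Si](C(C)C)(C(C)C)C(C)C)cc([C@@H]2CCc3c(O[Si](C(C)C)(C(C)C)C(C)C)cc(O)c(CC=C(C)C)c3O2)c1 | intermediate
27 | (S)-2-(3-hydroxy-5-methoxyphenyl)-8-(3-methylbut-2-enyl)chroman-5,7-diol | COc1cc(O)cc([C@@H]2CCc3c(O)cc(O)c(CC=C(C)C)c3O2)c1 | target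

Total step count: 11 (steps 7 and 8 build the cyclobutenone arm).
Longest linear sequence: 9 steps (steps 1–6, 9, 10, 11).

**Steps most likely to fail**

1. Step 10. Capture of the vinylketene by the tethered ynol ether may lose out to ketene dimerisation, photoreversion to the cyclobutenone or thermal fragmentation of the ynol ether, because the [2+2] transition state has to build a bridgehead cyclobutene. The fallback takes the tether out of the benzannulation and runs it as the known intermolecular Danheiser reaction; it sets out from 15 and 19 and comes back to the route at 27. Irradiation (350 nm, toluene, 0.2 M, rt, then 60 °C) of 19 in excess with ynol ether 15 should give 4-bromo-3-{(S)-3-bromo-1-[3-methoxy-5-(triisopropylsilyloxy)phenyl]propoxy}-2-(3-methylbut-2-enyl)-5-(triisopropylsilyloxy)phenol F1. In F1, C7–C8, C4a–C8a and C6–C7 are formed as before and O1–C2 is already in place, while C4–C4a is still open (bromine on C4a and on C4). Silylation of the C7 phenol (TIPSCl, imidazole, DMF) should give the tris-silyl dibromide F2. Activated zinc (Zn*, THF, rt) inserts into the primary bromide only, giving the alkylzinc bromide F3, and intramolecular Negishi coupling (Pd(OAc)2, SPhos, THF, 50 °C) closes ring C to (S)-2-[3-methoxy-5-(triisopropylsilyloxy)phenyl]-8-(3-methylbut-2-enyl)-5,7-bis(triisopropylsilyloxy)chroman F4. Bu4NF/AcOH then gives 27.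

2. Step 9. Zinc insertion and transmetalation may be slower than protodemetalation, 1,3-elimination of the γ-oxy organozinc or desilylation of the vinylogous silyl ester 19. The fallback avoids a preformed organometallic: 15 and 19 are joined directly by nickel-catalysed reductive cross-electrophile coupling (NiBr2(dme), 4,4'-di-tert-butyl-2,2'-bipyridine, Mn, DMA, rt), a known way to couple primary alkyl bromides with vinyl bromides. It sets out from 15 and 19 and comes back at 21; no new compound is made on the way (entry F0).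

3. Step 6. n-BuLi may attack the primary bromide (bromine–lithium exchange or substitution) in competition with elimination at the dichlorovinyl ether. The fallback keeps oxygen at the chain terminus through the organolithium step and installs the bromide afterwards; it sets out from 10 and comes back at 15. Alcohol 10 is silylated (TMSCl, Et3N, CH2Cl2) to the trimethylsilyl ether F5, which is taken through n-BuLi, CuI and prenyl bromide as in step 6 to the ynol ether silyl ether F6. K2CO3 in MeOH at 0 °C should free the primary alcohol F7 without touching the aryl TIPS ether. TsCl, Et3N and DMAP give the tosylate F8, and LiBr in acetone at rt gives 15.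

**Further compounds**

F1 | step 10 | 4-bromo-3-{(S)-3-bromo-1-[3-methoxy-5-(triisopropylsilyloxy)phenyl]propoxy}-2-(3-methylbut-2-enyl)-5-(triisopropylsilyloxy)phenol | CC(C)=CCc1c(O)cc(O[Si](C(C)C)(C(C)C)C(C)C)c(Br)c1O[C@@H](CCBr)c1cc(OC)cc(O[Si](C(C)C)(C(C)C)C(C)C)c1
F2 | step 10 | (S)-{[4-bromo-5-{3-bromo-1-[3-methoxy-5-(triisopropylsilyloxy)phenyl]propoxy}-6-(3-methylbut-2-enyl)-1,3-phenylene]bis(oxy)}bis(triisopropylsilane) | CC(C)=CCc1c(O[Si](C(C)C)(C(C)C)C(C)C)cc(O[Si](C(C)C)(C(C)C)C(C)C)c(Br)c1O[C@@H](CCBr)c1cc(OC)cc(O[Si](C(C)C)(C(C)C)C(C)C)c1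
F3 | step 10 | (S)-{3-[2-bromo-6-(3-methylbut-2-enyl)-3,5-bis(triisopropylsilyloxy)phenoxy]-3-[3-methoxy-5-(triisopropylsilyloxy)phenyl]propyl}zinc bromide | CC(C)=CCc1c(O[Si](C(C)C)(C(C)C)C(C)C)cc(O[Si](C(C)C)(C(C)C)C(C)C)c(Br)c1O[C@@H](CC[Zn]Br)c1cc(OC)cc(O[Si](C(C)C)(C(C)C)C(C)C)c1
F4 | step 10 | (S)-2-[3-methoxy-5-(triisopropylsilyloxy)phenyl]-8-(3-methylbut-2-enyl)-5,7-bis(triisopropylsilyloxy)chroman | COc1cc(O[Si](C(C)C)(C(C)C)C(C)C)cc([C@@H]2CCc3c(O[Si](C(C)C)(C(C)C)C(C)C)cc(O[Si](C(C)C)(C(C)C)C(C)C)c(CC=C(C)C)c3O2)c1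
F0 | step 9 | none | none
F5 | step 6 | (S,E)-{3-[1-(1,2-dichlorovinyloxy)-3-(trimethylsilyloxy)propyl]-5-methoxyphenoxy}triisopropylsilane | Cl/C=C(/Cl)O[C@@H](CCO[Si](C)(C)C)c1cc(OC)cc(O[Si](C(C)C)(C(C)C)C(C)C)c1
F6 | step 6 | (S)-{3-methoxy-5-[1-(5-methylhex-4-en-1-ynyloxy)-3-(trimethylsilyloxy)propyl]phenoxy}triisopropylsilane | CC(C)=CCC#CO[C@@H](CCO[Si](C)(C)C)c1cc(OC)cc(O[Si](C(C)C)(C(C)C)C(C)C)c1
F7 | step 6 | (S)-3-[3-methoxy-5-(triisopropylsilyloxy)phenyl]-3-(5-methylhex-4-en-1-ynyloxy)propan-1-ol | CC(C)=CCC#CO[C@@H](CCO)c1cc(OC)cc(O[Si](C(C)C)(C(C)C)C(C)C)c1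
F8 | step 6 | (S)-3-[3-methoxy-5-(triisopropylsilyloxy)phenyl]-3-(5-methylhex-4-en-1-ynyloxy)propyl 4-methylbenzenesulfonate | CC(C)=CCC#CO[C@@H](CCOS(=O)(=O)c1ccc(C)cc1)c1cc(OC)cc(O[Si](C(C)C)(C(C)C)C(C)C)c1
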